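**Remark (assumption):** Commercial (R)-citronellal of high enantiomeric purity is assumed, because its C3 center becomes C11' unchanged and a remote-methyl epimer could not be removed later.

## Structural features

The target is a 2-methyl-1,4-naphthoquinone (ring A the benzo ring, ring B the quinonoid ring) whose C3 carries, through the methylene C1', a sixteen-carbon chain with four methyl branches, i.e. a phylloquinone skeleton hydroxylated at C5'. The chain holds an E-trisubstituted alkene C2'=C3' and three stereocenters: the carbinol C5' (S) and the methyl-bearing methines C7' (R) and C11' (R). C5' and C7' stand in a 1,3-relation across C6', whereas C7' and C11' are 1,5-related and, in the target, far from any functional group. The quinone is the fragile part: it is electrophilic, reducible and light-sensitive, base deprotonates the doubly activated C1' methylene, and the C2'=C3' alkene, to which the C5' hydroxyl is homoallylic, can lose its geometry or move into conjugation. The real difficulty lies in the saturated half: C7' and C11' have no neighbouring handle, and epimers differing only there cannot be expected to separate, so each must be set with high fidelity and never eroded. C11' maps onto C3 of (R)-citronellal. The key step exploits the fact that the C7' methyl stands two carbons from the oxygenated C5': C5'–C6'–C7'(CH3)–C8' is the C1–C4 pattern of a 3-methylalk-4-enoate, so C6'–C7' can be forged by an orthoester Claisen rearrangement that trades an easily controlled carbinol at C9' for the C7' center. The remaining atoms C1'–C4' and the ring are then attached to the ester carbon C5' by propargylation, methylalumination and coupling to a preformed quinone.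

## Logic of the disconnections

**21 ⇒ 20.** Only the O–Si bond at C5' is cut. The reason is that the organoaluminium and low-valent nickel chemistry one step earlier is cleaner without a free hydroxyl. Nothing is gained in skeleton. The demand is a desilylation that avoids base, since the quinone and its C1' methylene do not tolerate it.

**20 ⇒ 18 + 19, and 19 ⇒ 16.** The sp3–sp2 bond C1'–C2' is cut, and behind it C3'–CH3 and C2'–Al. This makes the E-trisubstituted alkene by a syn addition whose geometry is fixed by mechanism, not by an olefination of uncertain E/Z ratio, and the quinone arrives complete. The gain is that the whole ring system is split off and the chain is reduced to a terminal alkyne. The forward step must place methyl on the internal alkyne carbon, couple with retention and without allylic transposition, and spare the quinone carbonyls.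

**18 ⇒ 17.** The bond between C3 of ring B and C1' is cut. 17 is commercial and holds every ring atom. The forward step must functionalise the single free quinonoid position once and leave ring A alone.

**16 ⇒ 15 ⇒ 13 + 14.** After the O–Si bond, C4'–C5' is cut. A carbinol flanked by a methylene that leads to an alkyne is the retron of carbonyl propargylation, and C5' is set as the bond forms. The chain shrinks to a C15 aldehyde that holds only the two methyl centers. The demand is catalyst control of the aldehyde face, because the β-methyl at C7' induces little, and γ-selective delivery so that an alkyne and not an allene results.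

**13 ⇒ 12 ⇒ 11.** No skeletal bond is cut; the aldehyde is traced to the ester oxidation level and the saturated C8'–C9' bond to an E-alkene. This uncovers the 3-methylalk-4-enoate. The partial reduction must stop at the aldehyde, and the saturation must not move the double bond toward C7' or C11'.

**11 ⇒ 7 + 8 (through 10 and 9).** C6'–C7' is cut, the alkene returns from C8'=C9' to C7'=C8' and the C9'–O bond is restored. A stereocenter with no handle (C7') is exchanged for a secondary allylic carbinol (C9') that can be set by carbonyl reduction and checked before it is spent. C5' and C6' come from 8, and the 1,5-dimethyl problem becomes one carbinol plus one chiral-pool methyl. The demand is complete 1,3-chirality transfer, which needs an enantiopure carbinol, a geometrically pure E-alkene and a single chair.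

**7 ⇒ 6 ⇒ 5 ⇒ 4 ⇒ 2 + 3.** The alkene is traced to an alkyne, the carbinol to a ketone, and C8'–C9' is cut. The alkyne guarantees the E geometry by trans-hydroalumination, and the ynone belongs to the class for which catalytic asymmetric reduction is most dependable. Direct enantioselective alkynylation of 2 would be two steps shorter but is less dependable for an α-unbranched aldehyde, and the purity reached here becomes the purity of C7'. The demand is catalyst control at C9' independent of C11'.

**2 ⇒ 1.** No skeletal bond is cut; the saturated terminus is traced to the trisubstituted alkene of the chiral-pool aldehyde that supplies C11'. Saturating here, and not together with C8'=C9' later, costs one step but leaves step 7 with a single unhindered disubstituted alkene. The alkene must be reduced in the presence of the aldehyde.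

## Other disconnections considered

**Alternative 1:** Ring B itself is cut: C1–C2, C3–C4 and C1–C8a (numbering of naphthol A1) are disconnected. This leaves the carbene complex (CO)5Cr=C(OMe)Ph A3 (zerovalent chromium), one CO ligand and the complete chain as the silyl-protected skipped enyne A2. The bond C4–C4a is not among those formed: it is the carbene carbon–ipso carbon bond already present in A3, and the third new bond runs from the inserted CO carbon to the ortho carbon of the phenyl ring.

- Forward: A2 and A3 would be warmed in an ether solvent. CO loss, alkyne insertion into Cr=C, CO insertion to a vinylketene, 6π-electrocyclisation and tautomerisation (Dötz benzannulation) would give A1. Oxidation with (NH4)2Ce(NO3)6 would then give 20.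
- In favour: the quinone appears only at the end, so no organometallic reagent meets it; on this point the alternative is better than step 12. Methyl and chain are of similar size, but either orientation of alkyne insertion leads to the same quinone after oxidation, so regiochemistry is harmless.
- Against: a stoichiometric chromium complex is needed. Dialkyl internal alkynes are the class most given to cyclobutenone, indene and furan side channels. The C1' methylene of A2 is both propargylic and allylic and can isomerise into conjugation on heating. Ring B is exactly the part that 17 supplies ready-made.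
- Comparison: structurally nothing difficult is simplified, since C5', C7', C11' and the E-alkene all remain in A2, which needs the chain chemistry of steps 1–10 plus a propynyl unit on C1'. Mechanistically a five-event cascade replaces one cross-coupling. In step count it would be longer by at least three operations. It is the equal of the chosen plan in tolerating the silyl ether and in the final deprotection.

**Alternative 2:** The cut is C4'–C5' with allylic transposition, giving 13 and the S-configured secondary allylic boronic ester A5. In A5 boron sits on C2', C3' bears the methyl, C4' is a terminal methylene and the ring is masked as the 1,4-dimethoxynaphthalene.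

- Forward: n-BuLi would convert A5 into its boronate complex and (CF3CO)2O into a less hindered, more Lewis-acidic borinic ester, which adds to 13 through C4' in a closed chair. With the C1' substituent and the aldehyde chain both equatorial, S at C2' maps onto S at C5' and the alkene reappears as E-C2'=C3', giving A4. (NH4)2Ce(NO3)6 would oxidise A4 directly to 21.
- In favour: one step makes the C–C bond, the trisubstituted alkene and C5'. No hydroxyl protection, aluminium or nickel is needed, and the quinone stays masked. On these points it is better than steps 9–13.
- Against: C7' and C11' are untouched, so 13, and with it steps 1–8 including the Claisen step, is still required. A5 would need about five operations from 17 (dimethyl ether, two-carbon homologation to an arylethyl carbamate, sparteine-mediated lithiation–borylation with an isopropenylboronic ester), and its purity would rest on a stoichiometric chiral diamine. The C3' methyl imposes A(1,2) strain on an equatorial C1' substituent, so the E preference is less secure than for an unsubstituted allyl unit, and any Z-alkene would also carry the wrong C5'. The secondary alcohol must survive the cerium oxidation.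
- Comparison: both plans set C5' in a closed six-membered boron transition state, under catalyst control in step 9 and substrate control here; in kind they are equal. The alternative is more convergent and would shorten the longest linear sequence by about two steps, while its total count would be about two higher. It complements the key step and does not replace it.

**Alternative 3:** No skeletal bond is cut; C7' and C11' are both traced to trisubstituted alkenes of the trienoate A7, which would come from (2E,6E)-farnesal A8 by an enantioselective acetate aldol addition and silylation.

- Forward: H2 and [Ir(cod)(L)][B(C6H3(CF3)2)4] (L a chiral pyridyl phosphinite, monovalent iridium) would saturate the three alkenes of A7. The catalyst must select the correct face of C4=C5 and of C8=C9 to give A6; C12=C13 creates no center. Partial reduction of the ester and one-carbon homologation to the terminal alkyne would then give 16, and steps 11–13 would finish.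
- In favour: all chain carbons come from one achiral C15 unit, both methyl centers arise in one catalytic operation, and 16 would be reached in about six operations against ten. This is a clear advantage in step economy.
- Against: both remote centers would depend on intermolecular catalyst control, and each needs a geometrically pure E-alkene. The C4=C5 alkene is allylic to the silyloxy center, so catalyst and substrate preferences may be matched or mismatched, and ionisation of the allylic silyl ether at a cationic iridium hydride is conceivable. The four possible C7'/C11' diastereomers cannot be expected to separate, and no intermediate allows either center to be checked and upgraded. The ligand is not a stock reagent.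
- Comparison: in the chosen plan C11' is bought and C7' is relayed intramolecularly from a carbinol whose purity can be measured before use; here both are set by reagent control in one step. Alternative 3 is the better plan in step count and in using hydrogen as the only stoichiometric reagent for the stereocenters. The chosen plan is the safer one in stereochemical fidelity. The end-games are identical.

Key step: step 6

## Route

Step 1
Reactants: 1 (R)-citronellal [(3R)-3,7-dimethyloct-6-enal]
Product: 2 (3R)-3,7-dimethyloctanal
Conditions: H2 (1 atm), 5% Pd/C, EtOAc, rt
Reagents that add atoms: none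
Why: Heterogeneous hydrogenation saturates the isolated trisubstituted alkene faster than the aliphatic aldehyde in a non-alcoholic solvent; the C3 center lies three bonds from the alkene and is not touched.

Step 2
Reactants: 2 (3R)-3,7-dimethyloctanal; 3 1-propynylmagnesium bromide
Product: 4 (6R)-6,10-dimethylundec-2-yn-4-ol (both C4 epimers)
Conditions: 3 (1.2 equiv), THF, −78 → 0 °C; aq. NH4Cl
Reagents that add atoms: none
Why: Grignard 1,2-addition of a weakly basic alkynyl nucleophile, which adds faster than it enolises the aldehyde; the C4 configuration is irrelevant because step 3 erases it.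

Step 3
Reactants: 4 (6R)-6,10-dimethylundec-2-yn-4-ol
Product: 5 (6R)-6,10-dimethylundec-2-yn-4-one
Conditions: Dess–Martin periodinane, NaHCO3, CH2Cl2, 0 °C → rt
Reagents that add atoms: none
Why: Dess–Martin oxidation of a secondary propargylic alcohol under buffered, non-basic conditions that should not isomerise the ynone to an allenone; C6 is β to the carbonyl and cannot epimerise.

Step 4
Reactants: 5 (6R)-6,10-dimethylundec-2-yn-4-one
Product: 6 (4S,6R)-6,10-dimethylundec-2-yn-4-ol
Conditions: Ru[(S,S)-TsNCHPhCHPhNH](p-cymene) (1 mol%, divalent ruthenium), i-PrOH, rt
Reagents that add atoms: none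
Why: Noyori asymmetric transfer hydrogenation of an alkynyl ketone: the Ru–H/N–H pair delivers hydride to the Re face with the alkynyl group in the place taken by aryl in aryl ketones, which with the (S,S) ligand should give the S carbinol; control is by the catalyst, the C6 methyl being too remote to interfere.

Step 5
Reactants: 6 (4S,6R)-6,10-dimethylundec-2-yn-4-ol
Product: 7 (2E,4S,6R)-6,10-dimethylundec-2-en-4-ol
Conditions: LiAlH4 (2 equiv), THF, 0 → 65 °C; aq. potassium sodium tartrate
Reagents that add atoms: none
Why: Alkoxide-directed trans-hydroalumination of a propargylic alcohol: intramolecular hydride delivery from the alkoxyaluminate gives a cyclic alkenylalanate whose protonolysis should leave only the E-alkene; C4 is not involved.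

Step 6
Reactants: 7 (2E,4S,6R)-6,10-dimethylundec-2-en-4-ol; 8 triethyl orthoacetate
Product: 11 ethyl (3S,4E,7R)-3,7,11-trimethyldodec-4-enoate, via mixed orthoester 9 (not isolated), via ketene acetal 10 (not isolated)
Conditions: 8 (6 equiv), EtCO2H (10 mol%), 138 °C, EtOH distilled off
Reagents that add atoms: none
Why: Propionic acid catalyses exchange of one ethoxy group of 8 for the carbinol oxygen to give mixed orthoester 9, which loses a second molecule of ethanol to give ketene acetal 10; 10 then undergoes a concerted, suprafacial [3,3]-sigmatropic shift in which C9'–O breaks and C6'–C7' forms. This is the Johnson–Claisen orthoester rearrangement, whose closest precedent is the conversion of secondary E-allylic alcohols into 3-methylalk-4-enoates for methyl-branched isoprenoid chains. No ring is closed; the six-membered array exists only as the chair transition state. The new center C7' (C3 of 11) is controlled by the configuration of C9' (C4 of 7) together with the E geometry of the alkene: in the chair with the C10' chain equatorial on C9' and the terminal methyl equatorial on C7', the new bond forms on the face of the allyl unit from which oxygen leaves, so that S at C9' becomes 3S in 11, which is 7'R once C8'=C9' is saturated. The selectivity needed is this chair over the chair with the chain axial, which would give the Z-alkene and the opposite configuration at C7', and over boat forms; it is secured by the 1,3-diaxial interaction that an axial chain would suffer with the ethoxy group on the ketene acetal carbon. A weak acid and continuous removal of ethanol keep ionisation of the allylic C–O bond, the one process that could scramble C9' before rearrangement, to a minimum. The new alkene C8'=C9' should be E and C11' is a spectator.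

Step 7
Reactants: 11 ethyl (3S,4E,7R)-3,7,11-trimethyldodec-4-enoate
Product: 12 ethyl (3R,7R)-3,7,11-trimethyldodecanoate
Conditions: H2 (1 atm), PtO2 (2 mol%), EtOAc, rt
Reagents that add atoms: none
Why: Catalytic hydrogenation of an unhindered E-disubstituted alkene; PtO2 is chosen over Pd because it has little tendency to move the double bond toward the allylic C3 center before saturation; the descriptor of C3 changes from S to R only because C4 loses priority.

Step 8
Reactants: 12 ethyl (3R,7R)-3,7,11-trimethyldodecanoate
Product: 13 (3R,7R)-3,7,11-trimethyldodecanal
Conditions: i-Bu2AlH (1.05 equiv), CH2Cl2, −78 °C; MeOH, then aq. potassium sodium tartrate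
Reagents that add atoms: none
Why: Partial reduction of an ester: the tetrahedral aluminium hemiacetal is stable at −78 °C and collapses to the aldehyde only on work-up; no stereocenter is α to the carbonyl, so nothing can epimerise.

Step 9
Reactants: 13 (3R,7R)-3,7,11-trimethyldodecanal; 14 allenylboronic acid pinacol ester [4,4,5,5-tetramethyl-2-(propa-1,2-dienyl)-1,3,2-dioxaborolane]
Product: 15 (4S,6R,10R)-6,10,14-trimethylpentadec-1-yn-4-ol
Conditions: 14 (1.5 equiv), (R)-TRIP [(R)-3,3'-bis(2,4,6-triisopropylphenyl)-1,1'-binaphthyl-2,2'-diyl hydrogen phosphate] (10 mol%), 4 Å MS, toluene, −20 → 0 °C; aq. NaHCO3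
Reagents that add atoms: none
Why: Chiral Brønsted acid-catalysed propargylboration: the allenylboronate adds through its γ-carbon in a closed six-membered chair (SE2'), which gives the homopropargylic and not the allenic alcohol; the phosphoric acid, hydrogen-bonded to a boronate oxygen and to the formyl hydrogen, should by the accepted model direct addition to the Re face and so set C4 of 15 (C5' of the target) as S under catalyst control.

Step 10
Reactants: 15 (4S,6R,10R)-6,10,14-trimethylpentadec-1-yn-4-ol
Product: 16 tert-butyldimethyl{[(4S,6R,10R)-6,10,14-trimethylpentadec-1-yn-4-yl]oxy}silane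
Conditions: TBSCl, imidazole, DMF, rt
Reagents that add atoms: tert-butyldimethylsilyl chloride, CC(C)(C)[Si](C)(C)Cl
Why: Standard silylation of a secondary alcohol; the silyl ether keeps the oxygen from consuming Me3Al, from chelating the alkenylalane and from interfering with nickel in step 12, and it can be removed without base.

Step 11
Reactants: 17 menadione (2-methylnaphthalene-1,4-dione)
Product: 18 2-(chloromethyl)-3-methylnaphthalene-1,4-dione
Conditions: 37% aq. CH2O, HCl (g), AcOH, rt (closed hood)
Reagents that add atoms: formaldehyde, C=O; hydrogen chloride, Cl
Why: Known chloromethylation of menadione at its only unsubstituted quinonoid carbon (hydroxymethylation by protonated formaldehyde, then substitution of the activated alcohol by chloride); ring A is deactivated by the two carbonyl groups and should not react.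

Step 12
Reactants: 16 tert-butyldimethyl{[(4S,6R,10R)-6,10,14-trimethylpentadec-1-yn-4-yl]oxy}silane; 18 2-(chloromethyl)-3-methylnaphthalene-1,4-dione
Product: 20 2-[(2E,5S,7R,11R)-5-(tert-butyldimethylsilyloxy)-3,7,11,15-tetramethylhexadec-2-enyl]-3-methylnaphthalene-1,4-dione, via alkenylalane 19 (not isolated)
Conditions: Me3Al (2.5 equiv), Cp2ZrCl2 (0.25 equiv), ClCH2CH2Cl, 0 °C → rt; evaporate volatiles, hexane then THF; 18 (0.8 equiv), NiCl2(PPh3)2 (5 mol%) pre-reduced with n-BuLi (10 mol%) to zerovalent nickel, −20 °C → rt; dil. HCl
Reagents that add atoms: trimethylaluminium, C[Al](C)C
Why: Zirconium-catalysed syn-methylalumination (Negishi carboalumination) places methyl on the internal and aluminium on the terminal alkyne carbon, which fixes the E geometry in 19; zerovalent nickel then inserts into the activated C–Cl bond of 18, the alkenyl group is transferred from aluminium and reductive elimination forms C1'–C2' with retention, a coupling known for chloromethylated quinones and alkenylalanes in prenylquinone synthesis. Excess Me3Al is removed before 18 is added so that the quinone meets only the less nucleophilic alkenylalane.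

Step 13
Reactants: 20 2-[(2E,5S,7R,11R)-5-(tert-butyldimethylsilyloxy)-3,7,11,15-tetramethylhexadec-2-enyl]-3-methylnaphthalene-1,4-dione
Product: 21 2-[(2E,5S,7R,11R)-5-hydroxy-3,7,11,15-tetramethylhexadec-2-enyl]-3-methylnaphthalene-1,4-dione
Conditions: HF·pyridine, THF/pyridine, 0 °C → rt, dark
Reagents that add atoms: none
Why: Fluoride-induced desilylation under mildly acidic conditions, chosen because the quinone and its C1' methylene do not tolerate basic fluoride sources; the homoallylic alcohol has no low-energy cationic pathway here and C5' is not affected.

## Compound list

1 | (R)-citronellal, (3R)-3,7-dimethyloct-6-enal | O=CC[C@H](C)CCC=C(C)C | starting material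
2 | (3R)-3,7-dimethyloctanal | O=CC[C@H](C)CCCC(C)C | intermediate
3 | 1-propynylmagnesium bromide | CC#C[Mg]Br | starting material
4 | (6R)-6,10-dimethylundec-2-yn-4-ol (both C4 epimers) | CC#CC(O)C[C@H](C)CCCC(C)C | intermediate
5 | (6R)-6,10-dimethylundec-2-yn-4-one | CC#CC(=O)C[C@H](C)CCCC(C)C | intermediate
6 | (4S,6R)-6,10-dimethylundec-2-yn-4-ol | CC#C[C@@H](O)C[C@H](C)CCCC(C)C | intermediate
7 | (2E,4S,6R)-6,10-dimethylundec-2-en-4-ol | C/C=C/[C@@H](O)C[C@H](C)CCCC(C)C | intermediate
8 | triethyl orthoacetate | CCOC(C)(OCC)OCC | starting material
9 | (2E,4S,6R)-4-(1,1-diethoxyethoxy)-6,10-dimethylundec-2-ene (mixed orthoester) | C/C=C/[C@@H](OC(C)(OCC)OCC)C[C@H](C)CCCC(C)C | intermediate (not isolated)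
10 | (2E,4S,6R)-4-[(1-ethoxyethenyl)oxy]-6,10-dimethylundec-2-ene (ketene acetal) | C/C=C/[C@@H](OC(=C)OCC)C[C@H](C)CCCC(C)C | intermediate (not isolated)
11 | ethyl (3S,4E,7R)-3,7,11-trimethyldodec-4-enoate | CCOC(=O)C[C@H](C)/C=C/C[C@H](C)CCCC(C)C | intermediate
12 | ethyl (3R,7R)-3,7,11-trimethyldodecanoate | CCOC(=O)C[C@H](C)CCC[C@H](C)CCCC(C)C | intermediate
13 | (3R,7R)-3,7,11-trimethyldodecanal | O=CC[C@H](C)CCC[C@H](C)CCCC(C)C | intermediate
14 | allenylboronic acid pinacol ester | C=C=CB1OC(C)(C)C(C)(C)O1 | starting material
15 | (4S,6R,10R)-6,10,14-trimethylpentadec-1-yn-4-ol | C#CC[C@@H](O)C[C@H](C)CCC[C@H](C)CCCC(C)C | intermediate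
16 | tert-butyldimethyl{[(4S,6R,10R)-6,10,14-trimethylpentadec-1-yn-4-yl]oxy}silane | C#CC[C@@H](O[Si](C)(C)C(C)(C)C)C[C@H](C)CCC[C@H](C)CCCC(C)C | intermediate
17 | menadione, 2-methylnaphthalene-1,4-dione | CC1=CC(=O)c2ccccc2C1=O | starting material
18 | 2-(chloromethyl)-3-methylnaphthalene-1,4-dione | CC1=C(CCl)C(=O)c2ccccc2C1=O | intermediate
19 | [(1E,4S,6R,10R)-4-(tert-butyldimethylsilyloxy)-2,6,10,14-tetramethylpentadec-1-enyl]dimethylalumane | C[Al](C)/C=C(\C)C[C@@H](O[Si](C)(C)C(C)(C)C)C[C@H](C)CCC[C@H](C)CCCC(C)C | intermediate (not isolated)
20 | 2-[(2E,5S,7R,11R)-5-(tert-butyldimethylsilyloxy)-3,7,11,15-tetramethylhexadec-2-enyl]-3-methylnaphthalene-1,4-dione | CC1=C(C/C=C(\C)C[C@@H](O[Si](C)(C)C(C)(C)C)C[C@H](C)CCC[C@H](C)CCCC(C)C)C(=O)c2ccccc2C1=O | intermediate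
21 | 2-[(2E,5S,7R,11R)-5-hydroxy-3,7,11,15-tetramethylhexadec-2-enyl]-3-methylnaphthalene-1,4-dione | CC1=C(C/C=C(\C)C[C@@H](O)C[C@H](C)CCC[C@H](C)CCCC(C)C)C(=O)c2ccccc2C1=O | target

## Step count and least certain steps

Total step count: 13. Longest linear sequence: 12 steps from 1 (steps 1–10, 12 and 13); 18 is a one-step branch from 17 (step 11).

**Step 6 (key step).** The most likely failure is partial loss of stereochemical fidelity. It could come from acid-induced ionisation and 1,3-transposition of the allylic C–O bond before rearrangement, or from leakage through the chair with the chain axial; elimination to a diene at 138 °C would cost material. Fallback from 7 back to 11: acetylation (Ac2O, pyridine) to (2E,4S,6R)-6,10-dimethylundec-2-en-4-yl acetate F1; enolisation with LiN(i-Pr)2 and trapping with Me3SiCl in THF at −78 °C to the O-trimethylsilyl ketene acetal F2, which should rearrange on warming to room temperature through the same chair without acid (Ireland–Claisen rearrangement); aqueous work-up to (3S,4E,7R)-3,7,11-trimethyldodec-4-enoic acid F3; EtI, K2CO3, DMF then returns to 11.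

**Step 9.** Facial selectivity may be incomplete with an α-unbranched aliphatic aldehyde, which would give the C5' epimer; a minor allenic product from α-attack is also possible. Fallback from 13 back to 15: Me3SI, NaH, DMSO (Corey–Chaykovsky) to 2-[(2R,6R)-2,6,10-trimethylundecyl]oxirane F4 as both oxirane epimers. Hydrolytic kinetic resolution follows, with H2O (0.55 equiv) and the (salen)Co(OAc) enantiomer that hydrolyses the 2R epimer; this is the (S,S) complex by the usual correlation for alkyl-substituted terminal epoxides, [N,N'-bis(3,5-di-tert-butylsalicylidene)cyclohexane-1,2-diaminato]cobalt acetate, trivalent cobalt. It leaves (2S)-2-[(2R,6R)-2,6,10-trimethylundecyl]oxirane F5 and removes the other epimer as (2R,4R,8R)-4,8,12-trimethyltridecane-1,2-diol F6. HC≡CLi·H2NCH2CH2NH2 in DMSO then opens F5 at its methylene carbon to give 15. The price is half the material and two extra steps.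

**Step 12.** Methylalumination may be incompletely regioselective, and residual organoaluminium or low-valent nickel may reduce the quinone or add to its carbonyl groups. Fallback from 17 and from 16 (through 19) back to 20: reductive methylation of 17 (Na2S2O4; then Me2SO4, KOH) to 1,4-dimethoxy-2-methylnaphthalene F7; chloromethylation (paraformaldehyde, HCl, AcOH) to 2-(chloromethyl)-1,4-dimethoxy-3-methylnaphthalene F8; coupling of F8 with 19 under Pd(PPh3)4 (zerovalent palladium) in THF to tert-butyl{[(2E,5S,7R,11R)-1-(1,4-dimethoxy-3-methylnaphthalen-2-yl)-3,7,11,15-tetramethylhexadec-2-en-5-yl]oxy}dimethylsilane F9; oxidative demethylation with (NH4)2Ce(NO3)6 in MeCN/H2O at 0 °C then gives 20. Here the organometallic step meets only an arene.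

**Step 4.** Enantioselectivity may erode, or 2-propanol may add in conjugate fashion to the ynone. Any 4R carbinol would end as the inseparable C7' epimer.

**Step 8.** The aluminium hemiacetal may collapse early, which would lead to over-reduction to the primary alcohol. Fallback from 12 back to 13: full reduction with LiAlH4 in THF at 0 °C to (3R,7R)-3,7,11-trimethyldodecan-1-ol F10, then Dess–Martin periodinane in CH2Cl2 to 13.

## Further compounds

F1 | step 6 | (2E,4S,6R)-6,10-dimethylundec-2-en-4-yl acetate | C/C=C/[C@@H](OC(C)=O)C[C@H](C)CCCC(C)C
F2 | step 6 | {[1-{[(2E,4S,6R)-6,10-dimethylundec-2-en-4-yl]oxy}ethenyl]oxy}trimethylsilane | C/C=C/[C@@H](OC(=C)O[Si](C)(C)C)C[C@H](C)CCCC(C)C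
F3 | step 6 | (3S,4E,7R)-3,7,11-trimethyldodec-4-enoic acid | OC(=O)C[C@H](C)/C=C/C[C@H](C)CCCC(C)C
F4 | step 9 | 2-[(2R,6R)-2,6,10-trimethylundecyl]oxirane (both oxirane epimers) | C1OC1C[C@H](C)CCC[C@H](C)CCCC(C)C
F5 | step 9 | (2S)-2-[(2R,6R)-2,6,10-trimethylundecyl]oxirane | C1O[C@H]1C[C@H](C)CCC[C@H](C)CCCC(C)C
F6 | step 9 | (2R,4R,8R)-4,8,12-trimethyltridecane-1,2-diol | OC[C@H](O)C[C@H](C)CCC[C@H](C)CCCC(C)C
F7 | step 12 | 1,4-dimethoxy-2-methylnaphthalene | COc1cc(C)c(OC)c2ccccc12
F8 | step 12 | 2-(chloromethyl)-1,4-dimethoxy-3-methylnaphthalene | COc1c(C)c(CCl)c(OC)c2ccccc12
F9 | step 12 | tert-butyl{[(2E,5S,7R,11R)-1-(1,4-dimethoxy-3-methylnaphthalen-2-yl)-3,7,11,15-tetramethylhexadec-2-en-5-yl]oxy}dimethylsilane | COc1c(C)c(C/C=C(\C)C[C@@H](O[Si](C)(C)C(C)(C)C)C[C@H](C)CCC[C@H](C)CCCC(C)C)c(OC)c2ccccc12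
F10 | step 8 | (3R,7R)-3,7,11-trimethyldodecan-1-ol | OCC[C@H](C)CCC[C@H](C)CCCC(C)C
A1 | alternative 1 | 4-methoxy-3-methyl-2-[(2E,5S,7R,11R)-5-(tert-butyldimethylsilyloxy)-3,7,11,15-tetramethylhexadec-2-enyl]naphthalen-1-ol | COc1c(C)c(C/C=C(\C)C[C@@H](O[Si](C)(C)C(C)(C)C)C[C@H](C)CCC[C@H](C)CCCC(C)C)c(O)c2ccccc12
A2 | alternative 1 | tert-butyldimethyl{[(5E,8S,10R,14R)-6,10,14,18-tetramethylnonadec-5-en-2-yn-8-yl]oxy}silane | CC#CC/C=C(\C)C[C@@H](O[Si](C)(C)C(C)(C)C)C[C@H](C)CCC[C@H](C)CCCC(C)C
A3 | alternative 1 | pentacarbonyl[methoxy(phenyl)carbene]chromium | COC(c1ccccc1)=[Cr](=C=O)(=C=O)(=C=O)(=C=O)=C=O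
A4 | alternative 2 | (2E,5S,7R,11R)-1-(1,4-dimethoxy-3-methylnaphthalen-2-yl)-3,7,11,15-tetramethylhexadec-2-en-5-ol | COc1c(C)c(C/C=C(\C)C[C@@H](O)C[C@H](C)CCC[C@H](C)CCCC(C)C)c(OC)c2ccccc12
A5 | alternative 2 | 2-[(2S)-1-(1,4-dimethoxy-3-methylnaphthalen-2-yl)-3-methylbut-3-en-2-yl]-4,4,5,5-tetramethyl-1,3,2-dioxaborolane | COc1c(C)c(C[C@H](B3OC(C)(C)C(C)(C)O3)C(C)=C)c(OC)c2ccccc12
A6 | alternative 3 | ethyl (3S,5R,9R)-3-(tert-butyldimethylsilyloxy)-5,9,13-trimethyltetradecanoate | CCOC(=O)C[C@@H](O[Si](C)(C)C(C)(C)C)C[C@H](C)CCC[C@H](C)CCCC(C)C
A7 | alternative 3 | ethyl (3R,4E,8E)-3-(tert-butyldimethylsilyloxy)-5,9,13-trimethyltetradeca-4,8,12-trienoate | CCOC(=O)C[C@@H](O[Si](C)(C)C(C)(C)C)/C=C(\C)CC/C=C(\C)CCC=C(C)C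
A8 | alternative 3 | (2E,6E)-farnesal, (2E,6E)-3,7,11-trimethyldodeca-2,6,10-trienal | O=C/C=C(\C)CC/C=C(\C)CCC=C(C)C
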